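A direct plan would buy ring A complete as 2,4,6-trimethoxytoluene A1, add the second C-methyl and a formyl group by formylation, ionic reduction and a second formylation to reach aldehyde A2, join A2 to 2-ethynylanisole A3 by acetylide addition and oxidation to ynone A4, free one ortho phenol with BCl3 to give A5, and close ring C last by a gold-catalysed oxyboration with peroxide work-up that also installs O3.
Its weakest steps would be:
- The formylation, reduction, formylation run-up: three linear steps that only turn A1 into A2, a simple hexasubstituted arene.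
- The BCl3 demethylation of A4: all three ring A oxygens are carried as methyl ethers and one is then removed again, on an acid- and chloride-sensitive ynone, which builds nothing.
- The closing oxyboration and oxidation of A5: a three-operation, one-flask step without precedent for 4-pyranone formation, which would have to beat 5-exo closure to the aurone and protodeauration, and on which the whole linear sequence is staked.

**Retrosynthetic overview**
- Ring A (C4a, C5 to C8, C8a) carries alternating oxygen (C5, C7, C8a) and carbon (C4a, 6-CH3, 8-CH3) substituents, the pattern of a propionate-derived triketide; it is therefore concealed as a 6-ethyl-5-methyl-2-pyranone and made last.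
- Key disconnection: the C5–C6 bond. The target skeleton is an isomer of pyrano[4,3-b]pyran-4,5-dione 11; methoxide opens the lactone and the ethyl CH2 closes onto the ester (lactone-to-phenol acyl shift), so the lactone C=O becomes O5, the lactone ring oxygen O7, the ethyl group C6 with its methyl, and the pyranone methyl 8-CH3.
- Ring order: ring C is built first, on triketide pyranone 4 used as a phenol surrogate (C3 acylation with benzyloxyacetic acid, aroyl transfer, cyclodehydration); ring A closes in the key step; O-methylation and hydrogenolysis finish.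
- How the weak steps are avoided: both C-methyls come from two propionyl units in one step; the ring oxygen is distinct from O5 and O7 from the start, so nothing is demethylated; O3 is carried in from benzyloxyacetic acid, so the last step is a hydrogenolysis. The target is achiral.

Key step: step 4

**Step 1**
Reactants: 1 methyl 3-oxopentanoate; 2 N-methoxy-N-methylpropanamide
Product: 4 6-ethyl-4-hydroxy-5-methyl-2H-pyran-2-one, via diketo ester 3 (not isolated)
Conditions: LiN(iPr)2 (2.2 equiv), THF, −78 to 0 °C; 2 (1.0 equiv), −78 to 0 °C; aq HCl; then DBU (1 equiv), PhMe, 90 °C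
Reagents that add atoms: none
Why: Huckin–Weiler dianion chemistry, in which the γ-carbanion of the β-keto ester dianion is acylated by the Weinreb amide (the chelated tetrahedral adduct prevents proton quench and over-addition) and DBU then closes the 3,5-diketo ester to the 4-hydroxy-2-pyranone by enol lactonisation.

**Step 2**
Reactants: 4 6-ethyl-4-hydroxy-5-methyl-2H-pyran-2-one; 5 (benzyloxy)acetic acid
Product: 7 3-[(benzyloxy)acetyl]-6-ethyl-4-hydroxy-5-methyl-2H-pyran-2-one, via O-acyl ester 6 (not isolated)
Conditions: 5 (1.1 equiv), DCC (1.2 equiv), DMAP (0.3 equiv), PhMe, rt then 80 °C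
Reagents that add atoms: none
Why: Steglich esterification of the acidic 4-hydroxyl followed by DMAP-mediated O-to-C acyl migration (Fries-type), the standard entry to 3-acyl-4-hydroxy-2-pyranones; C3 is the only free nucleophilic carbon of 4.

**Step 3**
Reactants: 7 3-[(benzyloxy)acetyl]-6-ethyl-4-hydroxy-5-methyl-2H-pyran-2-one; 8 2-methoxybenzoyl chloride
Product: 11 3-(benzyloxy)-7-ethyl-2-(2-methoxyphenyl)-8-methyl-4H,5H-pyrano[4,3-b]pyran-4,5-dione, via O-aroyl ester 9 (not isolated), via 1,3-diketone 10 (not isolated)
Conditions: 8 (1.15 equiv), K2CO3 (4 equiv), DMAP (0.1 equiv), acetone, 0 °C to reflux; filter, concentrate; then p-TsOH·H2O (0.2 equiv), PhMe, 80 °C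
Reagents that add atoms: none
Why: Baker–Venkataraman sequence with the pyranone as phenol surrogate, that is O-aroylation, carbonate-mediated aroyl shift to the OCH2 carbon next to the ketone (carbonate is too weak to deprotonate the 6-ethyl group), and acid-catalysed cyclodehydration of the 4-hydroxyl onto the aryl ketone to give the 4-pyranone ring C.

**Step 4**
Reactants: 11 3-(benzyloxy)-7-ethyl-2-(2-methoxyphenyl)-8-methyl-4H,5H-pyrano[4,3-b]pyran-4,5-dione
Product: 13 3-(benzyloxy)-5,7-dihydroxy-2-(2-methoxyphenyl)-6,8-dimethyl-4H-chromen-4-one, via pyranone ester 12 (not isolated)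
Conditions: NaH (4 equiv), MeOH (1.2 equiv), THF, 0 to 65 °C; then aq HCl
Reagents that add atoms: methanol CO (methoxy group of 12 only)
Why: Methoxide (from NaH and MeOH) adds to the lactone carbonyl C5 of the 2-pyranone ring and the C5–O6 bond breaks, which gives the 4-oxopyran-3-carboxylate 12 with a 3-oxopentan-2-yl chain on the former C8a; excess NaH then generates the enolate at the CH2 of that ethyl ketone, which attacks the ester in a Dieckmann condensation and forms the C5–C6 bond, and loss of methoxide with double enolisation gives the bis-phenoxide of 13, which makes the sequence irreversible. The closest known reaction type is the alkoxide-induced rearrangement of enol lactones into cyclic 1,3-diones (3-alkylidenephthalides into indane-1,3-diones, 3-alkylisocoumarins into naphthalene-1,3-diols, 6-methyl-2-pyranones of the triacetic acid lactone family into phloroglucinols) and the base-induced conversion of fused bis-pyranones into polyketide phenols. Only ring A closes, in a 6-(enolendo)-exo-trig mode; ring C and the O1–C8a bond are carried through unchanged. No stereocentre is formed, and the CH(CH3) centre of racemic 12 is lost on aromatisation. The step needs C-acylation at the ethyl CH2 (C6) and not reclosure through oxygen or aldol attack on the C4 carbonyl: relactonisation only returns 11, the aldol adduct would be a bridged ring that cannot aromatise and reverts, and only the Dieckmann product is drained by aromatisation. Because the more acidic C8–H is deprotonated first and lowers the reactivity of the ester, a hydride base in THF with a limited amount of methanol is used in place of methanolic methoxide.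

**Step 5**
Reactants: 13 3-(benzyloxy)-5,7-dihydroxy-2-(2-methoxyphenyl)-6,8-dimethyl-4H-chromen-4-one
Product: 14 3-(benzyloxy)-5,7-dimethoxy-2-(2-methoxyphenyl)-6,8-dimethyl-4H-chromen-4-one
Conditions: Me2SO4 (4 equiv), K2CO3 (5 equiv), acetone, reflux
Reagents that add atoms: dimethyl sulfate COS(=O)(=O)OC (both new O-methyl groups)
Why: Williamson O-methylation with a hard electrophile and a weak base, which favours O- over C-alkylation of the phloroglucinol-type ring, with excess reagent and reflux for the hydrogen-bonded 5-hydroxyl while the benzyl ether keeps O3 masked.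

**Step 6**
Reactants: 14 3-(benzyloxy)-5,7-dimethoxy-2-(2-methoxyphenyl)-6,8-dimethyl-4H-chromen-4-one
Product: 15 3-hydroxy-5,7-dimethoxy-2-(2-methoxyphenyl)-6,8-dimethyl-4H-chromen-4-one
Conditions: H2 (1 atm), Pd/C (10 wt %), EtOAc–MeOH, rt
Reagents that add atoms: none
Why: Hydrogenolysis of the benzyl ether over palladium on carbon; the tetrasubstituted C2–C3 double bond of the vinylogous ester and the aryl methyl ethers should be inert under these conditions.

**Compound list**
1 | methyl 3-oxopentanoate | CCC(=O)CC(=O)OC | starting material
2 | N-methoxy-N-methylpropanamide | CCC(=O)N(C)OC | starting material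
3 | methyl 4-methyl-3,5-dioxoheptanoate (racemic, enolisable) | CCC(=O)C(C)C(=O)CC(=O)OC | intermediate
4 | 6-ethyl-4-hydroxy-5-methyl-2H-pyran-2-one | CCC1=C(C)C(O)=CC(=O)O1 | intermediate
5 | (benzyloxy)acetic acid | OC(=O)COCc1ccccc1 | starting material
6 | 6-ethyl-5-methyl-2-oxo-2H-pyran-4-yl (benzyloxy)acetate | CCC1=C(C)C(OC(=O)COCc2ccccc2)=CC(=O)O1 | intermediate
7 | 3-[(benzyloxy)acetyl]-6-ethyl-4-hydroxy-5-methyl-2H-pyran-2-one | CCC1=C(C)C(O)=C(C(=O)COCc2ccccc2)C(=O)O1 | intermediate
8 | 2-methoxybenzoyl chloride | COc1ccccc1C(Cl)=O | starting material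
9 | 3-[(benzyloxy)acetyl]-6-ethyl-5-methyl-2-oxo-2H-pyran-4-yl 2-methoxybenzoate | CCC1=C(C)C(OC(=O)c2ccccc2OC)=C(C(=O)COCc2ccccc2)C(=O)O1 | intermediate
10 | 2-(benzyloxy)-1-(6-ethyl-4-hydroxy-5-methyl-2-oxo-2H-pyran-3-yl)-3-(2-methoxyphenyl)propane-1,3-dione (racemic, enolisable) | CCC1=C(C)C(O)=C(C(=O)C(OCc2ccccc2)C(=O)c2ccccc2OC)C(=O)O1 | intermediate
11 | 3-(benzyloxy)-7-ethyl-2-(2-methoxyphenyl)-8-methyl-4H,5H-pyrano[4,3-b]pyran-4,5-dione | CCC1=C(C)C2=C(C(=O)O1)C(=O)C(OCc1ccccc1)=C(c1ccccc1OC)O2 | intermediate
12 | methyl 5-(benzyloxy)-6-(2-methoxyphenyl)-4-oxo-2-(3-oxopentan-2-yl)-4H-pyran-3-carboxylate (racemic) | CCC(=O)C(C)C1=C(C(=O)OC)C(=O)C(OCc2ccccc2)=C(c2ccccc2OC)O1 | intermediate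
13 | 3-(benzyloxy)-5,7-dihydroxy-2-(2-methoxyphenyl)-6,8-dimethyl-4H-chromen-4-one | COc1ccccc1-c1oc2c(C)c(O)c(C)c(O)c2c(=O)c1OCc1ccccc1 | intermediate
14 | 3-(benzyloxy)-5,7-dimethoxy-2-(2-methoxyphenyl)-6,8-dimethyl-4H-chromen-4-one | COc1ccccc1-c1oc2c(C)c(OC)c(C)c(OC)c2c(=O)c1OCc1ccccc1 | intermediate
15 | 3-hydroxy-5,7-dimethoxy-2-(2-methoxyphenyl)-6,8-dimethyl-4H-chromen-4-one (achiral) | COc1ccccc1-c1oc2c(C)c(OC)c(C)c(OC)c2c(=O)c1O | target

**Step count and risks**
Total steps: 6. Longest linear sequence: 6.

Steps most likely to fail:

1. Step 4 (key step). The acyl shift may stall because deprotonation at C8–H deactivates the ester of 12, while methoxide opens ring C at C2 or traces of hydroxide hydrolyse the ester and cause decarboxylation. The fallback sets out from 4 (with 8) and comes back at 13; it frees ring A before ring C exists. Pyranone 4 would be isomerised with NaOMe in MeOH at 160–185 °C in a sealed vessel to 2,4-dimethylbenzene-1,3,5-triol F1, where no second ring can interfere. Commercial methyl (benzyloxy)acetate would be C-aroylated with 8 (LiN(SiMe3)2, 2.1 equiv, THF, −78 °C) to methyl 2-(benzyloxy)-3-(2-methoxyphenyl)-3-oxopropanoate F2. Thermal condensation of F1 with F2 (Ph2O, 200–240 °C; aroylketene C-acylation at the single free ring position, then cyclodehydration, a Mentzer-type chromone synthesis) would give 13.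

2. Step 3. The aroyl group may end on the side-chain enol oxygen or be lost by cleavage of the activated enol ester instead of migrating to carbon, and cyclodehydration may engage the lactone oxygen. The fallback sets out from 7 and comes back at 11; it replaces acyl transfer by aldol condensation and oxidative cyclisation. Condensation of 7 with 2-methoxybenzaldehyde (piperidine, CHCl3, reflux) would give the chalcone analogue 3-[(2Z)-2-(benzyloxy)-3-(2-methoxyphenyl)prop-2-enoyl]-6-ethyl-4-hydroxy-5-methyl-2H-pyran-2-one F3. Oxa-Michael closure and dehydrogenation of F3 with I2 (catalytic) in DMSO at 120 °C would give 11.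

3. Step 5. Methylation of the hydrogen-bonded 5-hydroxyl, flanked by the 6-methyl group, may remain incomplete, or the ambident phenoxide may be C-methylated with loss of aromaticity. The fallback sets out from 13 and comes back at 14 without a new intermediate. It uses a Mitsunobu etherification (MeOH, PPh3, diisopropyl azodicarboxylate, THF, 0 °C to rt), in which the phenol is the acid partner of a redox condensation and no free phenoxide meets an alkylating agent.

**Further compounds**
F1 | step 4 | 2,4-dimethylbenzene-1,3,5-triol | Cc1c(O)cc(O)c(C)c1O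
F2 | step 4 | methyl 2-(benzyloxy)-3-(2-methoxyphenyl)-3-oxopropanoate (racemic) | COC(=O)C(OCc1ccccc1)C(=O)c1ccccc1OC
F3 | step 3 | 3-[(2Z)-2-(benzyloxy)-3-(2-methoxyphenyl)prop-2-enoyl]-6-ethyl-4-hydroxy-5-methyl-2H-pyran-2-one | CCC1=C(C)C(O)=C(C(=O)/C(OCc2ccccc2)=C/c2ccccc2OC)C(=O)O1
F0 | step 5 | none | none
A1 | direct plan | 2,4,6-trimethoxytoluene | Cc1c(OC)cc(OC)cc1OC
A2 | direct plan | 2,4,6-trimethoxy-3,5-dimethylbenzaldehyde | O=Cc1c(OC)c(C)c(OC)c(C)c1OC
A3 | direct plan | 2-ethynylanisole | COc1ccccc1C#C
A4 | direct plan | 3-(2-methoxyphenyl)-1-(2,4,6-trimethoxy-3,5-dimethylphenyl)prop-2-yn-1-one | COc1ccccc1C#CC(=O)c1c(OC)c(C)c(OC)c(C)c1OC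
A5 | direct plan | 1-(2-hydroxy-4,6-dimethoxy-3,5-dimethylphenyl)-3-(2-methoxyphenyl)prop-2-yn-1-one | COc1ccccc1C#CC(=O)c1c(O)c(C)c(OC)c(C)c1OC
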